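**Plan**
- Retrosynthesis: the C2 acetate goes back to a ketone and the C15 acid to a silyl-protected allylic alcohol; the decalin is then cut at C1–C2 and C9–C10 in one move.
- This is possible because C2 is the only oxygenated ring carbon and lies between the methylenes C1 and C3 of ring A, so it can be an acyl radical. C1, C10 and C20 are then an isopropenyl group, and the exocyclic C8=C17 of ring B is what an allylstannane leaves when tin departs from C17.
- The open-chain Se-phenyl selenoester is cut at C8=C9 (Z-selective Wittig reaction of a C8 ketone with a C9–C15 ylide) and at C2–C3 (Arndt–Eistert homologation); the C3–C8 bond is a ring bond of a cyclohexenone.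
- Forward: (S)-carvone is dimethylated at its α′ carbon (future C4), opened to a keto acid, homologated, oxygenated at C17, joined to the side chain, stannylated and made into the selenoester. Ring A and then ring B close in one radical chain; reduction, acetylation and oxidation of C15 finish.
- Stereochemistry: C5 is the carvone stereocentre; C10 and C9 follow from it through a chair–chair transition state and the Z olefin; C2 comes from equatorial hydride attack; 13E from a syn carboalumination.

Key step: step 19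

Remark: labdane numbering (C1–C20) is used for all positions, also in open-chain intermediates; the target SMILES is read as 2β-acetoxylabda-8(17),13E-dien-15-oic acid with 2R,5S,9S,10S configuration.

Step 1
Reactants: 1 (S)-(+)-carvone, (5S)-2-methyl-5-(prop-1-en-2-yl)cyclohex-2-en-1-one
Product: 3 (5S)-2,6-dimethyl-5-(prop-1-en-2-yl)cyclohex-2-en-1-one (6-methylcarvone; C6 epimers), via lithium dienolate 2 (not isolated)
Conditions: LiN(i-Pr)2, THF, −78 °C; MeI, −78 to 0 °C
Reagents that add atoms: iodomethane CI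
Why: Kinetic deprotonation of the enone at the α′ methylene by the hindered amide gives the cross-conjugated dienolate, which is C-methylated (enolate alkylation); the carvone stereocentre is untouched and the new centre is erased in step 2.

Step 2
Reactants: 3 6-methylcarvone
Product: 5 (5R)-2,6,6-trimethyl-5-(prop-1-en-2-yl)cyclohex-2-en-1-one (6,6-dimethylcarvone), via lithium dienolate 4 (not isolated)
Conditions: LiN(i-Pr)2, THF, −78 °C; MeI, DMPU, −78 °C to rt
Reagents that add atoms: iodomethane CI
Why: The second enolate alkylation is regiospecific because the α′ carbon carries the only remaining α′ hydrogen, and it creates the quaternary carbon that becomes C4 with C18 and C19 (the descriptor changes by priority only).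

Step 3
Reactants: 5 6,6-dimethylcarvone
Product: 7 (3R)-6-hydroxy-2,2,6-trimethyl-3-(prop-1-en-2-yl)cyclohexan-1-one (carbinol epimers), via lithium enolate 6 (not isolated)
Conditions: LiBH(s-Bu)3, THF, −78 °C; then 2-(benzenesulfonyl)-3-phenyloxaziridine, −78 to −20 °C; H2O
Reagents that add atoms: 2-(benzenesulfonyl)-3-phenyloxaziridine O=S(=O)(N1OC1c1ccccc1)c1ccccc1
Why: The bulky borohydride adds hydride 1,4 to the β-unsubstituted enone whose carbonyl is shielded by the quaternary carbon, and the regiodefined enolate is hydroxylated at its only α carbon (conjugate reduction then enolate oxidation); the new carbinol centre is destroyed in step 4.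

Step 4
Reactants: 7 ketol
Product: 8 (3R)-2,2-dimethyl-6-oxo-3-(prop-1-en-2-yl)heptanoic acid
Conditions: H5IO6, THF/H2O, 0 °C to rt
Reagents that add atoms: periodic acid O[I](=O)(O)(O)(O)O
Why: Periodate cleavage of the α-ketol breaks the bond between the carbonyl carbon and the carbinol carbon, giving the acid (future C3) and the methyl ketone (C8 with C17) and sparing the 1,1-disubstituted alkene.

Step 5
Reactants: 8 keto acid
Product: 10 (4R)-1-diazo-3,3-dimethyl-4-(prop-1-en-2-yl)octane-2,7-dione, via acid chloride 9 (not isolated)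
Conditions: 1-chloro-N,N,2-trimethylprop-1-en-1-amine, CH2Cl2, 0 °C; then CH2N2 (excess), Et2O, 0 °C
Reagents that add atoms: diazomethane C=[N+]=[N-]
Why: The α-chloroenamine makes the acid chloride without free HCl, so the isopropenyl group is safe, and diazomethane is acylated by the acid chloride much faster than it attacks the methyl ketone (first half of the Arndt–Eistert homologation).

Step 6
Reactants: 10 diazoketone
Product: 12 methyl (4R)-3,3-dimethyl-7-oxo-4-(prop-1-en-2-yl)octanoate, via ketene 11 (not isolated)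
Conditions: hν (350 nm), MeOH, rt
Reagents that add atoms: methanol CO
Why: Photochemical Wolff rearrangement shifts the tertiary alkyl group and methanol traps the ketene, which places the C3 methylene between C4 and the C2 carboxyl; direct irradiation avoids metal carbenoids that could cyclopropanate the nearby alkene.

Step 7
Reactants: 12 keto ester
Product: 14 methyl (4R)-8-hydroxy-3,3-dimethyl-7-oxo-4-(prop-1-en-2-yl)octanoate, via potassium enolate 13 (not isolated)
Conditions: KN(SiMe3)2, THF, −78 °C; then 2-(benzenesulfonyl)-3-phenyloxaziridine, −78 °C; H2O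
Reagents that add atoms: 2-(benzenesulfonyl)-3-phenyloxaziridine O=S(=O)(N1OC1c1ccccc1)c1ccccc1
Why: Kinetic deprotonation by the hindered amide should take the methyl protons (C17) of the methyl ketone in preference to the C7 methylene and the less acidic ester α protons, and the enolate is oxidised at carbon (enolate hydroxylation) without touching the alkene.

Step 8
Reactants: 14 hydroxy ketone
Product: 15 methyl (4R)-8-[(tert-butyldimethylsilyl)oxy]-3,3-dimethyl-7-oxo-4-(prop-1-en-2-yl)octanoate
Conditions: t-BuMe2SiCl, imidazole, DMF, rt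
Reagents that add atoms: tert-butyldimethylsilyl chloride CC(C)(C)[Si](C)(C)Cl
Why: Silylation of the primary alcohol gives the α-silyloxy ketone that the stereoselective olefination of step 13 requires.

Step 9
Reactants: 16 5-chloropent-1-yne
Product: 18 methyl (2E)-6-chloro-3-methylhex-2-enoate, via alkenylalane 17 (not isolated)
Conditions: Me3Al, Cp2ZrCl2 (cat.), CH2Cl2, 0 °C to rt; then ClCO2Me, 0 °C to rt
Reagents that add atoms: trimethylaluminium C[Al](C)C; methyl chloroformate COC(=O)Cl
Why: Zirconium-catalysed carboalumination adds methyl and aluminium syn across the terminal alkyne with the metal on the terminal carbon, and acylation of the alkenylalane proceeds with retention, which fixes the 13E geometry; the alkyl chloride is inert.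

Step 10
Reactants: 18 chloro enoate
Product: 19 (2E)-6-chloro-3-methylhex-2-en-1-ol
Conditions: i-Bu2AlH, CH2Cl2, −78 °C
Reagents that add atoms: none
Why: The aluminium hydride reduces the conjugated ester 1,2 to the allylic alcohol without affecting the alkyl chloride or the olefin geometry.

Step 11
Reactants: 19 allylic alcohol
Product: 20 tert-butyl{[(2E)-6-chloro-3-methylhex-2-en-1-yl]oxy}diphenylsilane
Conditions: t-BuPh2SiCl, imidazole, CH2Cl2, rt
Reagents that add atoms: tert-butyldiphenylsilyl chloride CC(C)(C)[Si](Cl)(c1ccccc1)c1ccccc1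
Why: Silylation masks the C15 oxygen with a group that resists ylide, mild acid, stannyl anion, hydroxide and radical conditions.

Step 12
Reactants: 20 chloride
Product: 22 {(4E)-6-[(tert-butyldiphenylsilyl)oxy]-4-methylhex-4-en-1-yl}triphenylphosphonium iodide, via iodide 21 (not isolated)
Conditions: NaI, PPh3, MeCN, reflux
Reagents that add atoms: sodium iodide [Na+].[I-]; triphenylphosphine c1ccc(cc1)P(c1ccccc1)c1ccccc1
Why: Finkelstein exchange gives the primary iodide, which quaternises triphenylphosphine by SN2; silyl ether and alkene are inert.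

Step 13
Reactants: 22 phosphonium iodide; 15 silyloxy ketone
Product: 24 methyl (4R,7Z,11E)-13-[(tert-butyldiphenylsilyl)oxy]-7-{[(tert-butyldimethylsilyl)oxy]methyl}-3,3,11-trimethyl-4-(prop-1-en-2-yl)trideca-7,11-dienoate, via ylide 23 (not isolated)
Conditions: KN(SiMe3)2, THF, −78 °C; then 15, −78 to 0 °C
Reagents that add atoms: none
Why: Wittig reaction of an unstabilised ylide with an α-silyloxy ketone, a substrate class known to give the Z-trisubstituted allylic ether under kinetic control, so that C11 lies cis to C17 and anti to C7 across C8=C9; the hindered ester and both silyl ethers tolerate the ylide at low temperature.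

Step 14
Reactants: 24 bis-silyl ether
Product: 25 methyl (4R,7Z,11E)-13-[(tert-butyldiphenylsilyl)oxy]-7-(hydroxymethyl)-3,3,11-trimethyl-4-(prop-1-en-2-yl)trideca-7,11-dienoate
Conditions: PPTS (cat.), MeOH, rt
Reagents that add atoms: none
Why: Acid-catalysed methanolysis removes the primary tert-butyldimethylsilyl ether much faster than the tert-butyldiphenylsilyl ether, so only the C17 hydroxyl is freed.

Step 15
Reactants: 25 allylic alcohol
Product: 27 methyl (4R,7Z,11E)-13-[(tert-butyldiphenylsilyl)oxy]-7-(chloromethyl)-3,3,11-trimethyl-4-(prop-1-en-2-yl)trideca-7,11-dienoate, via mesylate 26 (not isolated)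
Conditions: MsCl, LiCl, 2,4,6-collidine, DMF, 0 °C
Reagents that add atoms: lithium chloride [Li+].[Cl-]; methanesulfonyl chloride CS(=O)(=O)Cl (chloride)
Why: Mesylation in the presence of chloride converts the primary allylic alcohol into the chloride by direct SN2 displacement, without allylic transposition or loss of the Z geometry.

Step 16
Reactants: 27 allylic chloride
Product: 28 methyl (4R,7Z,11E)-13-[(tert-butyldiphenylsilyl)oxy]-3,3,11-trimethyl-4-(prop-1-en-2-yl)-7-[(tributylstannyl)methyl]trideca-7,11-dienoate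
Conditions: Bu3SnLi (from Bu3SnH and LiN(i-Pr)2, THF, 0 °C), THF, −78 °C
Reagents that add atoms: tributylstannyllithium [Li][Sn](CCCC)(CCCC)CCCC
Why: The stannyl anion displaces the primary allylic chloride by SN2 within minutes at −78 °C with retention of olefin geometry, far faster than it attacks the hindered ester; no conjugate acceptor is present.

Step 17
Reactants: 28 stannyl ester
Product: 29 (4R,7Z,11E)-13-[(tert-butyldiphenylsilyl)oxy]-3,3,11-trimethyl-4-(prop-1-en-2-yl)-7-[(tributylstannyl)methyl]trideca-7,11-dienoic acid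
Conditions: LiOH, THF/MeOH/H2O, 40 °C; then cold dilute HCl to pH 5
Reagents that add atoms: lithium hydroxide [Li+].[OH-]
Why: Saponification of the methyl ester; allylstannane and silyl ether tolerate aqueous base, and acidification is stopped at pH 5 so that the allylstannane is not protonolysed.

Step 18
Reactants: 29 acid
Product: 30 Se-phenyl (4R,7Z,11E)-13-[(tert-butyldiphenylsilyl)oxy]-3,3,11-trimethyl-4-(prop-1-en-2-yl)-7-[(tributylstannyl)methyl]trideca-7,11-dieneselenoate
Conditions: (PhSe)2, Bu3P, CH2Cl2, rt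
Reagents that add atoms: diphenyl diselenide c1ccc(cc1)[Se][Se]c1ccccc1
Why: The acid is activated as an acyloxyphosphonium salt and captured by phenylselenolate under neutral conditions (selenoester formation), which spares the allylstannane and the alkenes.

Step 19
Reactants: 30 selenoester
Product: 31 (5S,9S,10S)-15-[(tert-butyldiphenylsilyl)oxy]labda-8(17),13E-dien-2-one
Conditions: Bu3SnH (0.2 equiv), AIBN (0.2 equiv), degassed PhH (0.005 M), 80 °C
Reagents that add atoms: none
Why: A stannyl radical abstracts PhSe from the selenoester, the C2 acyl radical adds to C1 (the CH2 end of the isopropenyl group), the resulting tertiary C10 radical adds to C9 of the allylstannane, and the C8 radical expels Bu3Sn• from C17, which forms C8=C17 and carries the chain without a stoichiometric hydride donor. The closest known reaction types are tin-mediated acyl radical polyene cascades of selenoesters and intramolecular SH2′ allyl transfer from allylstannanes. Ring A closes 6-endo-trig (C1–C2) and ring B closes 6-endo-trig (C9–C10). C10 and C9 are set by the C5 stereocentre through a chair–chair transition state with C6 equatorial on the nascent ring A, which gives the trans ring fusion with C20 axial (10β), while the Z olefin holds C11 anti to C7 and hence equatorial (9β). The step needs 6-endo over 5-exo closure at both alkenes, secured by the fully substituted internal carbons C10 and C8, and cyclisation ahead of decarbonylation or reduction, secured by the primary acyl radical, the gem-dimethyl group at C4, high dilution and the hydride-free chain.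

Step 20
Reactants: 31 ketone
Product: 32 (2R,5S,9S,10S)-15-[(tert-butyldiphenylsilyl)oxy]labda-8(17),13E-dien-2β-ol
Conditions: LiBH(s-Bu)3, THF, −78 °C; H2O
Reagents that add atoms: none
Why: The bulky hydride attacks C2 from the α face (equatorial attack) because the β face is blocked by the syn-axial methyl groups on C4 and C10, which gives the axial 2β alcohol (substrate-controlled ketone reduction).

Step 21
Reactants: 32 alcohol
Product: 33 2β-acetoxy-15-[(tert-butyldiphenylsilyl)oxy]labda-8(17),13E-diene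
Conditions: Ac2O, DMAP, pyridine, 40 °C
Reagents that add atoms: acetic anhydride CC(=O)OC(C)=O
Why: DMAP-catalysed acylation esterifies the hindered axial secondary alcohol, the only nucleophilic group present.

Step 22
Reactants: 33 acetate
Product: 34 2β-acetoxylabda-8(17),13E-dien-15-ol
Conditions: Bu4NF, AcOH, THF, rt
Reagents that add atoms: none
Why: Fluoride cleaves the silyl ether, and the acetic acid buffer keeps the acetate from being transesterified.

Step 23
Reactants: 34 allylic alcohol
Product: 35 2β-acetoxylabda-8(17),13E-dien-15-al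
Conditions: MnO2, CH2Cl2, rt
Reagents that add atoms: none
Why: MnO2 oxidises only the allylic alcohol, under neutral conditions that preserve the 13E geometry, the exocyclic alkene and the acetate.

Step 24
Reactants: 35 enal
Product: 36 2β-acetoxylabda-8(17),13E-dien-15-oic acid (target)
Conditions: NaClO2, NaH2PO4, 2-methylbut-2-ene, t-BuOH/H2O, 0 °C to rt
Reagents that add atoms: sodium chlorite [Na+].[O-]Cl=O
Why: Pinnick oxidation converts the enal into the acid without isomerising the conjugated double bond, and the alkene scavenger removes hypochlorous acid before it can attack the exocyclic methylene.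

**Compound list**
1 | (S)-(+)-carvone, (5S)-2-methyl-5-(prop-1-en-2-yl)cyclohex-2-en-1-one | CC1=CC[C@H](C(C)=C)CC1=O | starting material
2 | lithium (3S)-6-methyl-3-(prop-1-en-2-yl)cyclohexa-1,5-dien-1-olate | [Li+].[O-]C1=C[C@@H](C(C)=C)CC=C1C | intermediate
3 | (5S)-2,6-dimethyl-5-(prop-1-en-2-yl)cyclohex-2-en-1-one (C6 epimers) | CC1=CC[C@H](C(C)=C)C(C)C1=O | intermediate
4 | lithium (3R)-2,6-dimethyl-3-(prop-1-en-2-yl)cyclohexa-1,5-dien-1-olate | [Li+].[O-]C1=C(C)[C@@H](C(C)=C)CC=C1C | intermediate
5 | (5R)-2,6,6-trimethyl-5-(prop-1-en-2-yl)cyclohex-2-en-1-one | CC1=CC[C@H](C(C)=C)C(C)(C)C1=O | intermediate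
6 | lithium (5R)-2,6,6-trimethyl-5-(prop-1-en-2-yl)cyclohex-1-en-1-olate | [Li+].[O-]C1=C(C)CC[C@H](C(C)=C)C1(C)C | intermediate
7 | (3R)-6-hydroxy-2,2,6-trimethyl-3-(prop-1-en-2-yl)cyclohexan-1-one (carbinol epimers) | CC1(O)CC[C@H](C(C)=C)C(C)(C)C1=O | intermediate
8 | (3R)-2,2-dimethyl-6-oxo-3-(prop-1-en-2-yl)heptanoic acid | C=C(C)[C@@H](CCC(C)=O)C(C)(C)C(=O)O | intermediate
9 | (3R)-2,2-dimethyl-6-oxo-3-(prop-1-en-2-yl)heptanoyl chloride | C=C(C)[C@@H](CCC(C)=O)C(C)(C)C(=O)Cl | intermediate
10 | (4R)-1-diazo-3,3-dimethyl-4-(prop-1-en-2-yl)octane-2,7-dione | C=C(C)[C@@H](CCC(C)=O)C(C)(C)C(=O)C=[N+]=[N-] | intermediate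
11 | (4R)-3,3-dimethyl-4-(prop-1-en-2-yl)oct-1-ene-1,7-dione (ketene) | C=C(C)[C@@H](CCC(C)=O)C(C)(C)C=C=O | intermediate
12 | methyl (4R)-3,3-dimethyl-7-oxo-4-(prop-1-en-2-yl)octanoate | C=C(C)[C@@H](CCC(C)=O)C(C)(C)CC(=O)OC | intermediate
13 | potassium (5R)-8-methoxy-6,6-dimethyl-8-oxo-5-(prop-1-en-2-yl)oct-1-en-2-olate | [K+].C=C(C)[C@@H](CCC(=C)[O-])C(C)(C)CC(=O)OC | intermediate
14 | methyl (4R)-8-hydroxy-3,3-dimethyl-7-oxo-4-(prop-1-en-2-yl)octanoate | C=C(C)[C@@H](CCC(=O)CO)C(C)(C)CC(=O)OC | intermediate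
15 | methyl (4R)-8-[(tert-butyldimethylsilyl)oxy]-3,3-dimethyl-7-oxo-4-(prop-1-en-2-yl)octanoate | C=C(C)[C@@H](CCC(=O)CO[Si](C)(C)C(C)(C)C)C(C)(C)CC(=O)OC | intermediate
16 | 5-chloropent-1-yne | C#CCCCCl | starting material
17 | [(1E)-5-chloro-2-methylpent-1-en-1-yl]dimethylalumane | C[Al](C)/C=C(\C)CCCCl | intermediate
18 | methyl (2E)-6-chloro-3-methylhex-2-enoate | COC(=O)/C=C(\C)CCCCl | intermediate
19 | (2E)-6-chloro-3-methylhex-2-en-1-ol | OC/C=C(\C)CCCCl | intermediate
20 | tert-butyl{[(2E)-6-chloro-3-methylhex-2-en-1-yl]oxy}diphenylsilane | CC(C)(C)[Si](OC/C=C(\C)CCCCl)(c1ccccc1)c1ccccc1 | intermediate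
21 | tert-butyl{[(2E)-6-iodo-3-methylhex-2-en-1-yl]oxy}diphenylsilane | CC(C)(C)[Si](OC/C=C(\C)CCCI)(c1ccccc1)c1ccccc1 | intermediate
22 | {(4E)-6-[(tert-butyldiphenylsilyl)oxy]-4-methylhex-4-en-1-yl}triphenylphosphonium iodide | [I-].CC(C)(C)[Si](OC/C=C(\C)CCC[P+](c1ccccc1)(c1ccccc1)c1ccccc1)(c1ccccc1)c1ccccc1 | intermediate
23 | {(4E)-6-[(tert-butyldiphenylsilyl)oxy]-4-methylhex-4-en-1-ylidene}triphenylphosphorane | CC(C)(C)[Si](OC/C=C(\C)CCC=P(c1ccccc1)(c1ccccc1)c1ccccc1)(c1ccccc1)c1ccccc1 | intermediate
24 | methyl (4R,7Z,11E)-13-[(tert-butyldiphenylsilyl)oxy]-7-{[(tert-butyldimethylsilyl)oxy]methyl}-3,3,11-trimethyl-4-(prop-1-en-2-yl)trideca-7,11-dienoate | C=C(C)[C@@H](CC/C(CO[Si](C)(C)C(C)(C)C)=C/CC/C(C)=C/CO[Si](c1ccccc1)(c1ccccc1)C(C)(C)C)C(C)(C)CC(=O)OC | intermediate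
25 | methyl (4R,7Z,11E)-13-[(tert-butyldiphenylsilyl)oxy]-7-(hydroxymethyl)-3,3,11-trimethyl-4-(prop-1-en-2-yl)trideca-7,11-dienoate | C=C(C)[C@@H](CC/C(CO)=C/CC/C(C)=C/CO[Si](c1ccccc1)(c1ccccc1)C(C)(C)C)C(C)(C)CC(=O)OC | intermediate
26 | methyl (4R,7Z,11E)-13-[(tert-butyldiphenylsilyl)oxy]-7-{[(methanesulfonyl)oxy]methyl}-3,3,11-trimethyl-4-(prop-1-en-2-yl)trideca-7,11-dienoate | C=C(C)[C@@H](CC/C(COS(C)(=O)=O)=C/CC/C(C)=C/CO[Si](c1ccccc1)(c1ccccc1)C(C)(C)C)C(C)(C)CC(=O)OC | intermediate
27 | methyl (4R,7Z,11E)-13-[(tert-butyldiphenylsilyl)oxy]-7-(chloromethyl)-3,3,11-trimethyl-4-(prop-1-en-2-yl)trideca-7,11-dienoate | C=C(C)[C@@H](CC/C(CCl)=C/CC/C(C)=C/CO[Si](c1ccccc1)(c1ccccc1)C(C)(C)C)C(C)(C)CC(=O)OC | intermediate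
28 | methyl (4R,7Z,11E)-13-[(tert-butyldiphenylsilyl)oxy]-3,3,11-trimethyl-4-(prop-1-en-2-yl)-7-[(tributylstannyl)methyl]trideca-7,11-dienoate | C=C(C)[C@@H](CC/C(C[Sn](CCCC)(CCCC)CCCC)=C/CC/C(C)=C/CO[Si](c1ccccc1)(c1ccccc1)C(C)(C)C)C(C)(C)CC(=O)OC | intermediate
29 | (4R,7Z,11E)-13-[(tert-butyldiphenylsilyl)oxy]-3,3,11-trimethyl-4-(prop-1-en-2-yl)-7-[(tributylstannyl)methyl]trideca-7,11-dienoic acid | C=C(C)[C@@H](CC/C(C[Sn](CCCC)(CCCC)CCCC)=C/CC/C(C)=C/CO[Si](c1ccccc1)(c1ccccc1)C(C)(C)C)C(C)(C)CC(=O)O | intermediate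
30 | Se-phenyl (4R,7Z,11E)-13-[(tert-butyldiphenylsilyl)oxy]-3,3,11-trimethyl-4-(prop-1-en-2-yl)-7-[(tributylstannyl)methyl]trideca-7,11-dieneselenoate | C=C(C)[C@@H](CC/C(C[Sn](CCCC)(CCCC)CCCC)=C/CC/C(C)=C/CO[Si](c1ccccc1)(c1ccccc1)C(C)(C)C)C(C)(C)CC(=O)[Se]c1ccccc1 | intermediate
31 | (5S,9S,10S)-15-[(tert-butyldiphenylsilyl)oxy]labda-8(17),13E-dien-2-one | C=C1CC[C@H]2C(C)(C)CC(=O)C[C@]2(C)[C@H]1CC/C(C)=C/CO[Si](c1ccccc1)(c1ccccc1)C(C)(C)C | intermediate
32 | (2R,5S,9S,10S)-15-[(tert-butyldiphenylsilyl)oxy]labda-8(17),13E-dien-2β-ol | C=C1CC[C@H]2C(C)(C)C[C@@H](O)C[C@]2(C)[C@H]1CC/C(C)=C/CO[Si](c1ccccc1)(c1ccccc1)C(C)(C)C | intermediate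
33 | 2β-acetoxy-15-[(tert-butyldiphenylsilyl)oxy]labda-8(17),13E-diene | C=C1CC[C@H]2C(C)(C)C[C@@H](OC(C)=O)C[C@]2(C)[C@H]1CC/C(C)=C/CO[Si](c1ccccc1)(c1ccccc1)C(C)(C)C | intermediate
34 | 2β-acetoxylabda-8(17),13E-dien-15-ol | C=C1CC[C@H]2C(C)(C)C[C@@H](OC(C)=O)C[C@]2(C)[C@H]1CC/C(C)=C/CO | intermediate
35 | 2β-acetoxylabda-8(17),13E-dien-15-al | C=C1CC[C@H]2C(C)(C)C[C@@H](OC(C)=O)C[C@]2(C)[C@H]1CC/C(C)=C/C=O | intermediate
36 | 2β-acetoxylabda-8(17),13E-dien-15-oic acid (2R,5S,9S,10S) | C=C1CC[C@H]2C(C)(C)C[C@@H](OC(C)=O)C[C@]2(C)[C@H]1CC/C(C)=C/C(=O)O | target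

**Step count**
Total: 24 steps. Longest linear sequence: 20 steps (steps 1–8 and 13–24); the side chain 22 takes 4 steps (9–12).

**Steps most likely to fail**

1. Step 19. The allylstannane may be lost by protonolysis on the way to 30, or the chain may stall so that the cascade stops after ring A. The fallback sets out from chloride 27 and replaces the stannyl terminator by a thio terminator with a stoichiometric chain carrier. Displacement with NaSPh in DMF at 0 °C should give the allyl phenyl sulfide methyl (4R,7Z,11E)-13-[(tert-butyldiphenylsilyl)oxy]-3,3,11-trimethyl-7-[(phenylsulfanyl)methyl]-4-(prop-1-en-2-yl)trideca-7,11-dienoate F1. Saponification with LiOH should give the acid F2, and (PhSe)2/Bu3P the Se-phenyl selenoester F3. Irradiation of F3 with (Bu3Sn)2 (1.2 equiv) in refluxing benzene at high dilution should run the same two ring closures; the C8 radical now expels a phenylthiyl radical, which is captured by the ditin and returns a stannyl radical. This radical allyl transfer from allyl sulfides is established and carries no acid-sensitive group; it comes back to the route at ketone 31.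

2. Step 13. The ylide may discriminate poorly between the two faces of approach (low Z/E ratio) or may enolise the ketone. The fallback sets out from chloride 20 and ketone 15 and uses a Horner–Wittig sequence with separation of diastereomers. LiPPh2 in THF followed by H2O2 should convert 20 into {(4E)-6-[(tert-butyldiphenylsilyl)oxy]-4-methylhex-4-en-1-yl}diphenylphosphine oxide F4. Its lithium derivative (n-BuLi, THF, −78 °C) should add to 15; the β-hydroxy phosphine oxides would be separated by chromatography. The (7S,8R) adduct methyl (4R,7S,8R,11E)-13-[(tert-butyldiphenylsilyl)oxy]-7-{[(tert-butyldimethylsilyl)oxy]methyl}-8-(diphenylphosphoryl)-7-hydroxy-3,3,11-trimethyl-4-(prop-1-en-2-yl)tridec-11-enoate F5 should then undergo stereospecific syn elimination with NaH in DMF and come back to the route at 24.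

3. Step 4. The ketol carbonyl lies between a quaternary and a tertiary carbon and may resist the addition that periodate cleavage of a ketol needs, so the cleavage may be slow or incomplete. The fallback sets out from ketol 7 and cleaves a glycol instead. LiAlH4 in Et2O should reduce 7 to the diol (4R)-1,3,3-trimethyl-4-(prop-1-en-2-yl)cyclohexane-1,2-diol F6. NaIO4 in THF/H2O should cleave it to the keto aldehyde (3R)-2,2-dimethyl-6-oxo-3-(prop-1-en-2-yl)heptanal F7. Pinnick oxidation (NaClO2, NaH2PO4, 2-methylbut-2-ene) of the non-enolisable aldehyde should come back to the route at acid 8.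

Further compounds
F1 | step 19 | methyl (4R,7Z,11E)-13-[(tert-butyldiphenylsilyl)oxy]-3,3,11-trimethyl-7-[(phenylsulfanyl)methyl]-4-(prop-1-en-2-yl)trideca-7,11-dienoate | C=C(C)[C@@H](CC/C(CSc1ccccc1)=C/CC/C(C)=C/CO[Si](c1ccccc1)(c1ccccc1)C(C)(C)C)C(C)(C)CC(=O)OC
F2 | step 19 | (4R,7Z,11E)-13-[(tert-butyldiphenylsilyl)oxy]-3,3,11-trimethyl-7-[(phenylsulfanyl)methyl]-4-(prop-1-en-2-yl)trideca-7,11-dienoic acid | C=C(C)[C@@H](CC/C(CSc1ccccc1)=C/CC/C(C)=C/CO[Si](c1ccccc1)(c1ccccc1)C(C)(C)C)C(C)(C)CC(=O)O
F3 | step 19 | Se-phenyl (4R,7Z,11E)-13-[(tert-butyldiphenylsilyl)oxy]-3,3,11-trimethyl-7-[(phenylsulfanyl)methyl]-4-(prop-1-en-2-yl)trideca-7,11-dieneselenoate | C=C(C)[C@@H](CC/C(CSc1ccccc1)=C/CC/C(C)=C/CO[Si](c1ccccc1)(c1ccccc1)C(C)(C)C)C(C)(C)CC(=O)[Se]c1ccccc1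
F4 | step 13 | {(4E)-6-[(tert-butyldiphenylsilyl)oxy]-4-methylhex-4-en-1-yl}diphenylphosphine oxide | O=P(CCC/C(C)=C/CO[Si](c1ccccc1)(c1ccccc1)C(C)(C)C)(c1ccccc1)c1ccccc1
F5 | step 13 | methyl (4R,7S,8R,11E)-13-[(tert-butyldiphenylsilyl)oxy]-7-{[(tert-butyldimethylsilyl)oxy]methyl}-8-(diphenylphosphoryl)-7-hydroxy-3,3,11-trimethyl-4-(prop-1-en-2-yl)tridec-11-enoate | C=C(C)[C@@H](CC[C@](O)(CO[Si](C)(C)C(C)(C)C)[C@@H](CC/C(C)=C/CO[Si](c1ccccc1)(c1ccccc1)C(C)(C)C)P(=O)(c1ccccc1)c1ccccc1)C(C)(C)CC(=O)OC
F6 | step 4 | (4R)-1,3,3-trimethyl-4-(prop-1-en-2-yl)cyclohexane-1,2-diol (carbinol epimers) | CC1(O)CC[C@H](C(C)=C)C(C)(C)C1O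
F7 | step 4 | (3R)-2,2-dimethyl-6-oxo-3-(prop-1-en-2-yl)heptanal | C=C(C)[C@@H](CCC(C)=O)C(C)(C)C=O
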